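Hydrindane numbering is used (C1 CH–OAc, C2 C=O, C3 CH2, C3a, C4–C7, C7a). Everything rests on cutting the C1–C2 bond of the cyclopentanone: its α-oxygenated ketone (C2=O next to C1–O) is the product pattern of a benzoin reaction. The key step is an NHC-catalysed intramolecular crossed benzoin closure of a 1,5-dialdehyde on a finished cyclohexane: the unbranched CH2CHO arm on C3a becomes the acyl anion and adds to the ring-bound CHO on C7a. In one operation it closes the five-membered ring and sets the C2 ketone, the C1 carbinol and its configuration. The trans ring fusion is preset by the trans-diequatorial arms, installed on (S)-cryptone.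

Key step: step 11

Remark on names: monocyclic intermediates carry their own systematic locants; where the text says C1–C7a it means the target locants defined above.
Assumption: the (S)-prolinol ether is taken to shield the enamine face that leads to the (S)-configured Michael adduct; should the sense be opposite, the enantiomeric catalyst is used.

Step 1
Reactants: 1 3-methylbutanal; 2 but-3-en-2-one
Product: 4 (S)-cryptone [(4S)-4-(propan-2-yl)cyclohex-2-en-1-one], via keto aldehyde 3 (not isolated)
Conditions: (S)-2-(methoxydiphenylmethyl)pyrrolidine (5 mol %), ethyl 3,4-dihydroxybenzoate (20 mol %), neat, 4 °C; then LiOH, iPrOH, rt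
Reagents that add atoms: none
Why: Enamine-catalysed Michael addition sets the isopropyl-bearing centre (C7) by shielding of one enamine face by the diarylmethyl group, and base-mediated intramolecular aldol condensation should then close the enone without touching that centre.

Step 2
Reactants: 4 (S)-cryptone
Product: 6 (2R,3S,4S)-3-ethenyl-4-(propan-2-yl)-2-(prop-2-en-1-yl)cyclohexan-1-one, via magnesium enolate 5 (not isolated)
Conditions: CH2=CHMgBr, CuBr·SMe2 (10 mol %), THF, −78 °C; then HMPA, allyl iodide, −78 → 0 °C
Reagents that add atoms: vinylmagnesium bromide, C=C[Mg]Br; allyl iodide, C=CCI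
Why: Copper-catalysed conjugate addition should deliver the vinyl group anti to the adjacent isopropyl group (C7a), and the regiodefined enolate should be allylated anti to the new vinyl group (C3a), a conjugate addition–enolate trapping that gives the all-trans ketone.

Step 3
Reactants: 6 all-trans allyl vinyl ketone
Product: 8 (2R,3S,4S)-2-(2,2-dimethoxyethyl)-3-(dimethoxymethyl)-4-(propan-2-yl)cyclohexan-1-one, via keto dialdehyde 7 (not isolated)
Conditions: O3, CH2Cl2/MeOH, −78 °C; Me2S, −78 °C → rt; then HC(OMe)3, CeCl3·7H2O (10 mol %), MeOH, rt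
Reagents that add atoms: trimethyl orthoformate, COC(OC)OC (methoxy groups of 8); ozone, [O-][O+]=O (its oxygen stays only in intermediate 7)
Why: Ozonolysis with reductive work-up cleaves both terminal alkenes, and cerium-catalysed acetalisation should protect the two aldehydes chemoselectively beside the ketone under conditions mild enough to avoid cyclodehydration of the γ-keto aldehyde; no stereocentre is formed and the all-equatorial arrangement is the stable one.

Step 4
Reactants: 8 bis(dimethyl acetal) ketone
Product: 10 (4R,5S,6R)-6-(2,2-dimethoxyethyl)-5-(dimethoxymethyl)-4-(propan-2-yl)cyclohex-2-en-1-one, via silyl enol ether 9 (not isolated)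
Conditions: LiN(iPr)2, Me3SiCl, THF, −78 °C; then Pd(OAc)2 (1.1 equiv), MeCN, rt
Reagents that add atoms: chlorotrimethylsilane, C[Si](C)(C)Cl (its silyl group stays only in intermediate 9; product 10 gains no atoms)
Why: Kinetic deprotonation occurs at the unsubstituted α-CH2 (C5), not at the substituted C3a, and Saegusa–Ito oxidation of the silyl enol ether should give the C5=C6 enone regiospecifically.

Step 5
Reactants: 10 enone
Product: 11 (1R,4R,5S,6R)-6-(2,2-dimethoxyethyl)-5-(dimethoxymethyl)-4-(propan-2-yl)cyclohex-2-en-1-ol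
Conditions: NaBH4, CeCl3·7H2O, MeOH, −78 → 0 °C
Reagents that add atoms: none
Why: Luche 1,2-reduction with axial hydride delivery should give the pseudo-equatorial C4 alcohol trans to the neighbouring side chain; this centre only isolates the alkene from the carbonyl and is erased in step 7.

Step 6
Reactants: 11 allylic alcohol
Product: 13 (1R,2S,3R,4R,5S,6S)-3-(2,2-dimethoxyethyl)-4-(dimethoxymethyl)-5-(propan-2-yl)-7-oxabicyclo[4.1.0]heptan-2-ol (oxirane cis to isopropyl), via bromohydrin 12 (not isolated)
Conditions: NBS, NaHCO3, THF/H2O, 0 °C; then K2CO3, MeOH, rt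
Reagents that add atoms: water, O; N-bromosuccinimide, O=C1CCC(=O)N1Br (its bromine stays only in intermediate 12)
Why: Bromohydrin formation by anti addition should place water trans-diaxially at C6, the carbon remote from the electron-withdrawing C4 carbinol (Fürst–Plattner opening of the bromonium ion formed anti to isopropyl), which sets the C6 oxygen cis to isopropyl, and base then closes the oxirane by backside displacement of bromide at C5, on the face that direct epoxidation would not reach.

Step 7
Reactants: 13 epoxy alcohol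
Product: 14 (1S,3R,4S,5S,6S)-3-(2,2-dimethoxyethyl)-4-(dimethoxymethyl)-5-(propan-2-yl)-7-oxabicyclo[4.1.0]heptan-2-one
Conditions: Dess–Martin periodinane, NaHCO3, CH2Cl2, 0 °C → rt
Reagents that add atoms: none
Why: Buffered Dess–Martin oxidation of the secondary alcohol should leave the oxirane and both acetals untouched.

Step 8
Reactants: 14 epoxy ketone
Product: 15 (1R,3R,4R,5S,6S)-3-(2,2-dimethoxyethyl)-4-(dimethoxymethyl)-2-methylidene-5-(propan-2-yl)-7-oxabicyclo[4.1.0]heptane
Conditions: Ph3PCH3Br, KOtBu, THF, 0 °C → rt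
Reagents that add atoms: methylenetriphenylphosphorane, C=P(c1ccccc1)(c1ccccc1)c1ccccc1 (made in the flask from methyltriphenylphosphonium bromide, C[P+](c1ccccc1)(c1ccccc1)c1ccccc1.[Br-])
Why: Wittig methylenation installs the exocyclic C4 methylene, and the only enolisable centre (C3a) already has its stable equatorial configuration.

Step 9
Reactants: 15 vinyl epoxide; 16 angelic acid
Product: 17 (1S,3R,4R,5S,6S)-3-(2,2-dimethoxyethyl)-4-(dimethoxymethyl)-6-hydroxy-2-methylidene-5-(propan-2-yl)cyclohexyl (2Z)-2-methylbut-2-enoate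
Conditions: angelic acid (3 equiv), Cs2CO3 (0.3 equiv), DMF, 60 °C
Reagents that add atoms: none
Why: SN2 opening of the vinyl epoxide by cesium angelate at the activated allylic carbon C5 is also the trans-diaxial (Fürst–Plattner) mode, so inversion should put the angelate on C5 trans to the free C6 hydroxyl, whose diaxial relation to the ester blocks acyl migration.

Step 10
Reactants: 17 angelate bis(dimethyl acetal)
Product: 18 (1S,2S,3S,4R,5R)-4-formyl-2-hydroxy-6-methylidene-5-(2-oxoethyl)-3-(propan-2-yl)cyclohexyl (2Z)-2-methylbut-2-enoate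
Conditions: Amberlyst-15, acetone/H2O, rt
Reagents that add atoms: water, O
Why: Mild acid-catalysed acetal hydrolysis should free both aldehydes while the allylic ester, the alkene and the hydroxyl survive; the all-equatorial dialdehyde is the stable epimer.

Step 11
Reactants: 18 dialdehyde
Product: 19 (1R,3aR,5S,6S,7S,7aR)-1,6-dihydroxy-4-methylidene-2-oxo-7-(propan-2-yl)octahydro-1H-inden-5-yl (2Z)-2-methylbut-2-enoate
Conditions: 2-(pentafluorophenyl)-6,7-dihydro-5H-pyrrolo[2,1-c][1,2,4]triazol-2-ium tetrafluoroborate (15 mol %), Et3N (15 mol %), CH2Cl2 (0.02 M), rt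
Reagents that add atoms: none
Why: The carbene from the triazolium salt adds to the unhindered aldehyde of the CH2CHO arm, proton transfer gives the nucleophilic enaminol (acyl anion equivalent), and this attacks the ring-bound aldehyde before the carbene is released: an intramolecular crossed benzoin reaction of a 1,5-dialdehyde, a known route to 2-hydroxycyclopentanones. The ring closes in the 5-exo-trig mode by forming only the C1–C2 bond, so the trans fusion is inherited from the trans-diequatorial arms on C3a and C7a. The new centre C1 is controlled by the ring: the carbinol oxygen should take the position anti to the C7a–C7 bond (cis to H-7a), away from the isopropyl-bearing carbon, and since this is also the more stable epimer a minor epimer can be equilibrated through the enol with mild base. The step needs chemoselectivity between the two aldehydes, which the substrate secures because the α-unbranched aldehyde forms the acyl anion much faster than the α-branched ring aldehyde, and the alternative ketol would be a strained trans-hydrindan-1-one. Aldol closure would give only four-membered rings, and dilution suppresses intermolecular pathways.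

Step 12
Reactants: 19 ketol
Product: 20 CNP0317011.1, (1R,3aR,5S,6S,7S,7aR)-1-acetoxy-6-hydroxy-4-methylidene-2-oxo-7-(propan-2-yl)octahydro-1H-inden-5-yl (2Z)-2-methylbut-2-enoate
Conditions: Ac2O (1.2 equiv), pyridine, CH2Cl2, 0 °C
Reagents that add atoms: acetic anhydride, CC(=O)OC(C)=O
Why: Acylation should take place at the accessible α-ketol hydroxyl on C1, because the axial C6 hydroxyl flanked by the isopropyl and angelate groups reacts far more slowly.

Compound list
1 | 3-methylbutanal (isovaleraldehyde) | CC(C)CC=O | starting material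
2 | but-3-en-2-one (methyl vinyl ketone) | CC(=O)C=C | starting material
3 | (2S)-5-oxo-2-(propan-2-yl)hexanal | O=C[C@H](C(C)C)CCC(C)=O | intermediate
4 | (4S)-4-(propan-2-yl)cyclohex-2-en-1-one, (S)-cryptone | O=C1C=C[C@H](C(C)C)CC1 | intermediate
5 | bromomagnesium 3-ethenyl-4-(propan-2-yl)cyclohex-1-en-1-olate, vinyl trans to isopropyl | Br[Mg]OC1=C[C@@H](C=C)[C@H](C(C)C)CC1 | intermediate
6 | (2R,3S,4S)-3-ethenyl-4-(propan-2-yl)-2-(prop-2-en-1-yl)cyclohexan-1-one, all-trans | O=C1[C@H](CC=C)[C@@H](C=C)[C@H](C(C)C)CC1 | intermediate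
7 | (1S,2R,6S)-3-oxo-2-(2-oxoethyl)-6-(propan-2-yl)cyclohexane-1-carbaldehyde | O=C1[C@H](CC=O)[C@@H](C=O)[C@H](C(C)C)CC1 | intermediate
8 | (2R,3S,4S)-2-(2,2-dimethoxyethyl)-3-(dimethoxymethyl)-4-(propan-2-yl)cyclohexan-1-one | O=C1[C@H](CC(OC)OC)[C@@H](C(OC)OC)[C@H](C(C)C)CC1 | intermediate
9 | trimethylsilyl enol ether of 8 with the C1=C6 double bond, ring centres unchanged | C[Si](C)(C)OC=1[C@H](CC(OC)OC)[C@@H](C(OC)OC)[C@H](C(C)C)CC=1 | intermediate
10 | (4R,5S,6R)-6-(2,2-dimethoxyethyl)-5-(dimethoxymethyl)-4-(propan-2-yl)cyclohex-2-en-1-one | O=C1[C@H](CC(OC)OC)[C@@H](C(OC)OC)[C@H](C(C)C)C=C1 | intermediate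
11 | (1R,4R,5S,6R)-6-(2,2-dimethoxyethyl)-5-(dimethoxymethyl)-4-(propan-2-yl)cyclohex-2-en-1-ol | O[C@H]1[C@H](CC(OC)OC)[C@@H](C(OC)OC)[C@H](C(C)C)C=C1 | intermediate
12 | 2-bromo-4-(2,2-dimethoxyethyl)-5-(dimethoxymethyl)-6-(propan-2-yl)cyclohexane-1,3-diol; Br cis to the C3 hydroxyl and trans-diaxial to the new C1 hydroxyl, which is cis to isopropyl | O[C@H]1[C@H](CC(OC)OC)[C@@H](C(OC)OC)[C@H](C(C)C)[C@H](O)[C@H]1Br | intermediate
13 | (1R,2S,3R,4R,5S,6S)-3-(2,2-dimethoxyethyl)-4-(dimethoxymethyl)-5-(propan-2-yl)-7-oxabicyclo[4.1.0]heptan-2-ol | O[C@H]1[C@H](CC(OC)OC)[C@@H](C(OC)OC)[C@H](C(C)C)[C@@H]2O[C@H]12 | intermediate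
14 | (1S,3R,4S,5S,6S)-3-(2,2-dimethoxyethyl)-4-(dimethoxymethyl)-5-(propan-2-yl)-7-oxabicyclo[4.1.0]heptan-2-one | O=C1[C@H](CC(OC)OC)[C@@H](C(OC)OC)[C@H](C(C)C)[C@@H]2O[C@H]12 | intermediate
15 | (1R,3R,4R,5S,6S)-3-(2,2-dimethoxyethyl)-4-(dimethoxymethyl)-2-methylidene-5-(propan-2-yl)-7-oxabicyclo[4.1.0]heptane | C=C1[C@H](CC(OC)OC)[C@@H](C(OC)OC)[C@H](C(C)C)[C@@H]2O[C@H]12 | intermediate
16 | angelic acid, (2Z)-2-methylbut-2-enoic acid | C/C=C(/C)C(=O)O | starting material
17 | (1S,3R,4R,5S,6S)-3-(2,2-dimethoxyethyl)-4-(dimethoxymethyl)-6-hydroxy-2-methylidene-5-(propan-2-yl)cyclohexyl (2Z)-2-methylbut-2-enoate | C=C1[C@H](CC(OC)OC)[C@@H](C(OC)OC)[C@H](C(C)C)[C@H](O)[C@H]1OC(=O)/C(C)=C\C | intermediate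
18 | (1S,2S,3S,4R,5R)-4-formyl-2-hydroxy-6-methylidene-5-(2-oxoethyl)-3-(propan-2-yl)cyclohexyl (2Z)-2-methylbut-2-enoate | C=C1[C@H](CC=O)[C@@H](C=O)[C@H](C(C)C)[C@H](O)[C@H]1OC(=O)/C(C)=C\C | intermediate
19 | (1R,3aR,5S,6S,7S,7aR)-1,6-dihydroxy-4-methylidene-2-oxo-7-(propan-2-yl)octahydro-1H-inden-5-yl (2Z)-2-methylbut-2-enoate | C=C1[C@@H]2CC(=O)[C@H](O)[C@H]2[C@H](C(C)C)[C@H](O)[C@H]1OC(=O)/C(C)=C\C | intermediate
20 | CNP0317011.1, (1R,3aR,5S,6S,7S,7aR)-1-acetoxy-6-hydroxy-4-methylidene-2-oxo-7-(propan-2-yl)octahydro-1H-inden-5-yl (2Z)-2-methylbut-2-enoate | C=C1[C@@H]2CC(=O)[C@H](OC(C)=O)[C@H]2[C@H](C(C)C)[C@H](O)[C@H]1OC(=O)/C(C)=C\C | target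

Total step count: 12. Longest linear sequence: 12 steps (fully linear from 1 and 2; 16 is used as purchased).

Steps most likely to fail

Step 11 (key step). Acyl anion formation could occur at the wrong aldehyde, or base-induced epimerisation at C7a and intermolecular condensation could outrun ring closure. Fallback: starting from dialdehyde 18, a reductive ketyl coupling replaces the umpolung. SmI2 with t-BuOH in THF at −78 °C should give intramolecular pinacol closure to the cis-1,2-diol F1 (drawn with both five-ring hydroxyls cis to H-7a). The less hindered C2 hydroxyl, flanked by the C3 methylene, is then oxidised with Ag2CO3 on Celite in refluxing toluene. Brief treatment with DBU equilibrates C1 if needed, and the sequence returns to ketol 19.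

Step 9. The carboxylate could attack the exocyclic methylene terminus (SN2') instead of C5, or slow opening could allow Z to E isomerisation of the angelate on prolonged heating. Fallback: starting from vinyl epoxide 15, the oxygen and the acyl group are introduced separately. KOH in DMSO/H2O at 80 °C opens the oxirane trans-diaxially to the trans-5,6-diol F2, with the acetals stable to base. Yamaguchi esterification (angelic acid, 2,4,6-trichlorobenzoyl chloride, Et3N, then DMAP, toluene) should then acylate the allylic C5 hydroxyl in preference to the C6 hydroxyl next to isopropyl, returning to 17.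

Step 6. The dimethyl acetals could be partly lost in the aqueous medium, or the oxirane could end up on the wrong face. Fallback: starting from allylic alcohol 11, the face is set by hydroxyl direction instead. Mitsunobu inversion (4-nitrobenzoic acid, PPh3, DIAD) gives the inverted 4-nitrobenzoate F3, and K2CO3 in MeOH frees the epimeric allylic alcohol F4, whose hydroxyl now lies on the isopropyl face. VO(acac)2 with t-BuOOH epoxidises syn to that hydroxyl to give the cis-epoxy alcohol F5, and Dess–Martin oxidation returns to epoxy ketone 14.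

Further compounds
F1 | step 11 | cis-1,2-diol: (2Z)-2-methylbut-2-enoate of 1,2,6-trihydroxy-4-methylidene-7-(propan-2-yl)octahydro-1H-inden-5-ol, both five-ring hydroxyls cis to H-7a, other centres as in 19 | C=C1[C@@H]2C[C@H](O)[C@H](O)[C@H]2[C@H](C(C)C)[C@H](O)[C@H]1OC(=O)/C(C)=C\C
F2 | step 9 | trans-diaxial diol: 4-(2,2-dimethoxyethyl)-5-(dimethoxymethyl)-3-methylidene-6-(propan-2-yl)cyclohexane-1,2-diol, C1 hydroxyl cis to isopropyl, C2 hydroxyl trans to it | C=C1[C@H](CC(OC)OC)[C@@H](C(OC)OC)[C@H](C(C)C)[C@H](O)[C@H]1O
F3 | step 6 | 4-nitrobenzoate of the C1 epimer of 11 | O=C(O[C@@H]1[C@H](CC(OC)OC)[C@@H](C(OC)OC)[C@H](C(C)C)C=C1)c1ccc(cc1)[N+](=O)[O-]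
F4 | step 6 | C1 epimer of allylic alcohol 11 (hydroxyl cis to isopropyl) | O[C@@H]1[C@H](CC(OC)OC)[C@@H](C(OC)OC)[C@H](C(C)C)C=C1
F5 | step 6 | C2 epimer of epoxy alcohol 13 (hydroxyl and oxirane both cis to isopropyl) | O[C@@H]1[C@H](CC(OC)OC)[C@@H](C(OC)OC)[C@H](C(C)C)[C@@H]2O[C@H]12
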